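**Plan**

- Retrosynthetic cuts, in order: the exocyclic C3=CH–Ar double bond (aldol condensation with O-silylated vanillin), the ring bond C3–C4 of the lactone (carbene C–H insertion), and the ester bond O1–C2 (acylation of 3-(3,4-dimethoxyphenyl)propan-1-ol).
- Enabling feature: C3 lies α to the lactone carbonyl C2, so it can be raised to a diazo carbon and turned into an electrophilic metal carbene (polarity reversal of an enolate carbon). C4 is, before ring closure, a plain CH2 five atoms away along C3–C2–O1–C5–C4, and its two hydrogens are enantiotopic.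
- Forward order: alcohol → bromoacetate → diazoacetate → closure of the only new ring (the γ-lactone) → aldol addition of protected vanillin at C3 → dehydration → desilylation. Both arene rings are bought.
- Stereochemistry: C4 (R) comes from catalyst control in the insertion and is not touched afterwards. The E double bond comes from the E1cB dehydration, which should give the more stable isomer with the aryl ring trans to the lactone carbonyl.

Key step: step 3

Remark: Rh2(4R-MPPIM)4, dirhodium tetrakis[methyl (4R)-2-oxo-1-(3-phenylpropanoyl)imidazolidine-4-carboxylate], is taken to induce the R configuration at C4; should the sense be the opposite, the 4S antipode of the catalyst is used with nothing else changed.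

**Route**

Step 1
Reactants: 1 3-(3,4-dimethoxyphenyl)propan-1-ol
Product: 2 3-(3,4-dimethoxyphenyl)propyl 2-bromoacetate
Conditions: BrCH2COBr, NaHCO3, MeCN, 0 °C
Reagents that add atoms: bromoacetyl bromide, BrCC(Br)=O
Why: O-acylation of a primary alcohol by an acid bromide (nucleophilic acyl substitution) is much faster than displacement of the alkyl bromide, and NaHCO3 takes up the HBr.

Step 2
Reactants: 2 3-(3,4-dimethoxyphenyl)propyl 2-bromoacetate
Product: 5 3-(3,4-dimethoxyphenyl)propyl 2-diazoacetate, via N-alkylated ditosylhydrazine 3 (not isolated), via tosylhydrazone ester 4 (not isolated)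
Conditions: TsNHNHTs, DBU, THF, 0 °C
Reagents that add atoms: N,N'-ditosylhydrazine, Cc1ccc(cc1)S(=O)(=O)NNS(=O)(=O)c1ccc(C)cc1
Why: Fukuyama diazoacetate synthesis, in which SN2 alkylation of the ditosylhydrazine anion by the bromoacetate is followed by two base-induced losses of p-toluenesulfinate (the second a Bamford–Stevens-type fragmentation), should give the diazo ester under conditions that leave the ester untouched.

Step 3
Reactants: 5 3-(3,4-dimethoxyphenyl)propyl 2-diazoacetate
Product: 6 (R)-4-(3,4-dimethoxybenzyl)dihydrofuran-2(3H)-one
Conditions: Rh2(4R-MPPIM)4 (1 mol %), CH2Cl2, reflux, slow addition of 5 (syringe pump)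
Reagents that add atoms: none
Why: The diazoacetate loses N2 at an axial site of the dirhodium carboxamidate (divalent rhodium) to give an electrophilic rhodium carbene at the future C3, which inserts in a concerted, asynchronous three-centre step into a C–H bond of the central CH2 of the propyl chain, the future C4 (hydride-like shift to the carbene carbon with C–C bond formation and retention at C4), and releases the catalyst. The closest known reaction type is the enantioselective intramolecular C–H insertion of diazoacetates of primary 3-arylpropanols under chiral dirhodium carboxamidate catalysis, established for β-benzyl-γ-butyrolactones. The lactone ring closes by 1,5-insertion, that is a five-membered ring C3–C2–O1–C5–C4 formed through a cyclic array of these five atoms plus the migrating hydrogen. The new stereocentre C4 is under catalyst control: the four N,O-bound imidazolidinone ligands, whose ester and N-acyl groups wall in the carbene, fix the orientation of the tethered chain so that only one of the two enantiotopic C–H bonds reaches the carbene carbon, which should give the R lactone in high enantiomeric excess. The step needs site selectivity for the C4–H bonds over the O–CH2 bonds (four-membered ring, deactivated by the acyloxy group), over the benzylic CH2 (six-membered ring), and over attack on the electron-rich arene or carbene dimerisation; the five-ring preference of acceptor-only carbenes, the low electrophilicity of the carboxamidate-bound carbene and slow addition at high dilution should secure it.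

Step 4
Reactants: 7 vanillin
Product: 8 4-(tert-butyldimethylsilyloxy)-3-methoxybenzaldehyde
Conditions: TBSCl, imidazole, DMF, rt
Reagents that add atoms: tert-butyldimethylsilyl chloride, CC(C)(C)[Si](C)(C)Cl
Why: Imidazole-promoted silylation of a phenol (Corey silyl ether protocol) masks the acidic OH so that the lithium enolate of step 5 is not quenched.

Step 5
Reactants: 6 (R)-4-(3,4-dimethoxybenzyl)dihydrofuran-2(3H)-one; 8 4-(tert-butyldimethylsilyloxy)-3-methoxybenzaldehyde
Product: 10 (3S,4R)-3-{[4-(tert-butyldimethylsilyloxy)-3-methoxyphenyl](hydroxy)methyl}-4-(3,4-dimethoxybenzyl)dihydrofuran-2(3H)-one (both carbinol epimers), via lithium enolate 9 (not isolated)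
Conditions: LiN(iPr)2, THF, −78 °C; then 8; then AcOH, −78 °C
Reagents that add atoms: none
Why: Lithium enolate aldol addition, in which kinetic deprotonation occurs at C3 (the only α-position) and the aldehyde adds anti to the C4 benzyl group, should give the 3,4-trans adduct; the two new centres are of no consequence because step 6 removes them, and C4 is not touched.

Step 6
Reactants: 10 (3S,4R)-3-{[4-(tert-butyldimethylsilyloxy)-3-methoxyphenyl](hydroxy)methyl}-4-(3,4-dimethoxybenzyl)dihydrofuran-2(3H)-one
Product: 12 (3E,4R)-3-[4-(tert-butyldimethylsilyloxy)-3-methoxybenzylidene]-4-(3,4-dimethoxybenzyl)dihydrofuran-2(3H)-one, via benzylic mesylate 11 (not isolated)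
Conditions: MsCl, Et3N, CH2Cl2, 0 °C; then DBU, 0 °C to rt
Reagents that add atoms: none
Why: Mesylation followed by E1cB elimination through the lactone enolate should give the E alkene from both carbinol epimers, because the intermediate enolate can rotate before loss of mesylate and the isomer with the aryl ring trans to the carbonyl and coplanar with the enoate is the more stable one; short exposure to DBU should leave C4–H in place.

Step 7
Reactants: 12 (3E,4R)-3-[4-(tert-butyldimethylsilyloxy)-3-methoxybenzylidene]-4-(3,4-dimethoxybenzyl)dihydrofuran-2(3H)-one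
Product: 13 (3E,4R)-4-(3,4-dimethoxybenzyl)-3-(4-hydroxy-3-methoxybenzylidene)dihydrofuran-2(3H)-one
Conditions: Bu4NF, AcOH, THF, 0 °C
Reagents that add atoms: none
Why: Fluoride-induced cleavage of an aryl silyl ether is fast at 0 °C, and the acetic acid buffer protonates the phenoxide at once, so the lactone, the E alkene and C4 should be unaffected.

**Compound list**

1 | 3-(3,4-dimethoxyphenyl)propan-1-ol | COc1ccc(CCCO)cc1OC | starting material
2 | 3-(3,4-dimethoxyphenyl)propyl 2-bromoacetate | COc1ccc(CCCOC(=O)CBr)cc1OC | intermediate
3 | 3-(3,4-dimethoxyphenyl)propyl 2-[1,2-bis(4-methylphenylsulfonyl)hydrazinyl]acetate (not isolated) | COc1ccc(CCCOC(=O)CN(NS(=O)(=O)c2ccc(C)cc2)S(=O)(=O)c2ccc(C)cc2)cc1OC | intermediate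
4 | 3-(3,4-dimethoxyphenyl)propyl 2-[2-(4-methylphenylsulfonyl)hydrazinylidene]acetate (not isolated) | COc1ccc(CCCOC(=O)C=NNS(=O)(=O)c2ccc(C)cc2)cc1OC | intermediate
5 | 3-(3,4-dimethoxyphenyl)propyl 2-diazoacetate | COc1ccc(CCCOC(=O)C=[N+]=[N-])cc1OC | intermediate
6 | (R)-4-(3,4-dimethoxybenzyl)dihydrofuran-2(3H)-one | COc1ccc(C[C@H]2COC(=O)C2)cc1OC | intermediate
7 | vanillin (4-hydroxy-3-methoxybenzaldehyde) | COc1cc(C=O)ccc1O | starting material
8 | 4-(tert-butyldimethylsilyloxy)-3-methoxybenzaldehyde | COc1cc(C=O)ccc1O[Si](C)(C)C(C)(C)C | intermediate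
9 | lithium enolate of 6 (not isolated) | COc1ccc(C[C@H]2COC([O-])=C2)cc1OC.[Li+] | intermediate
10 | (3S,4R)-3-{[4-(tert-butyldimethylsilyloxy)-3-methoxyphenyl](hydroxy)methyl}-4-(3,4-dimethoxybenzyl)dihydrofuran-2(3H)-one, carbinol centre as both epimers | O=C1OC[C@H](Cc2ccc(OC)c(OC)c2)[C@H]1C(O)c1ccc(O[Si](C)(C)C(C)(C)C)c(OC)c1 | intermediate
11 | methanesulfonate of 10 at the benzylic hydroxyl, both epimers (not isolated) | O=C1OC[C@H](Cc2ccc(OC)c(OC)c2)[C@H]1C(OS(C)(=O)=O)c1ccc(O[Si](C)(C)C(C)(C)C)c(OC)c1 | intermediate
12 | (3E,4R)-3-[4-(tert-butyldimethylsilyloxy)-3-methoxybenzylidene]-4-(3,4-dimethoxybenzyl)dihydrofuran-2(3H)-one | COc1cc(/C=C2/C(=O)OC[C@@H]2Cc2ccc(OC)c(OC)c2)ccc1O[Si](C)(C)C(C)(C)C | intermediate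
13 | (3E,4R)-4-(3,4-dimethoxybenzyl)-3-(4-hydroxy-3-methoxybenzylidene)dihydrofuran-2(3H)-one | COc1cc(/C=C2/C(=O)OC[C@@H]2Cc2ccc(OC)c(OC)c2)ccc1O | target

**Summary**

Total step count: 7. Longest linear sequence: 6 steps (steps 1, 2, 3, 5, 6 and 7, from 1).

Steps most likely to fail:

Step 3. The carbene may insert at a wrong site (benzylic or O-adjacent C–H), attack the dimethoxyarene, dimerise, or discriminate poorly between the two enantiotopic C–H bonds. The fallback sets the centre by auxiliary-controlled alkylation and closes the ring at O1–C2 instead; it sets out from 1 and comes back at 6. Alcohol 1 is oxidised (TEMPO cat., PhI(OAc)2, MeCN/H2O) to 3-(3,4-dimethoxyphenyl)propanoic acid F1. The acid is activated as the pivalic mixed anhydride (pivaloyl chloride, Et3N, THF) and joined to (S)-4-benzyloxazolidin-2-one in the presence of LiCl to give (S)-4-benzyl-3-[3-(3,4-dimethoxyphenyl)propanoyl]oxazolidin-2-one F2. Evans alkylation (NaN(SiMe3)2, THF, −78 °C, then tert-butyl bromoacetate) should take place on the face of the chelated Z-enolate away from the auxiliary benzyl group and give tert-butyl (3R)-4-[(4S)-4-benzyl-2-oxooxazolidin-3-yl]-3-(3,4-dimethoxybenzyl)-4-oxobutanoate F3. Reduction of the imide carbonyl with LiBH4 (THF, a little water, 0 °C) releases the auxiliary and gives tert-butyl (3R)-4-(3,4-dimethoxyphenyl)-3-(hydroxymethyl)butanoate F4, which on treatment with CF3CO2H in CH2Cl2 loses the tert-butyl group and lactonises to 6.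

Step 6. The elimination may show poor geometric control, or the base may move the new double bond into the ring, which would erase C4. The fallback replaces aldol addition and dehydration by a Horner–Wadsworth–Emmons olefination; it sets out from 6 and comes back at 12. Lactone 6 is treated with LiN(iPr)2 (2.2 equivalents) and ClP(O)(OEt)2 in THF at −78 °C to rt; the enol phosphate formed first should undergo 1,3-phosphorus migration to give diethyl [(4S)-4-(3,4-dimethoxybenzyl)-2-oxotetrahydrofuran-3-yl]phosphonate F5 (same spatial arrangement at C4 as in 6, the descriptor changes only because phosphorus outranks oxygen). Deprotonation with KOtBu in THF and addition of aldehyde 8 should give 12, the E geometry arising from the reversible addition and syn-elimination of the stabilised phosphonate.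

Step 2. DBU may attack the bromoacetate in competition with the hydrazine, the second loss of sulfinate may be incomplete, or the diazo ester may decompose on purification. The fallback builds the diazo group by diazo transfer and deacylation; it sets out from 1 and comes back at 5, replacing steps 1 and 2. Alcohol 1 is heated with 2,2,6-trimethyl-4H-1,3-dioxin-4-one in xylene at 140 °C (acetylketene transfer) to give 3-(3,4-dimethoxyphenyl)propyl 3-oxobutanoate F6. Regitz diazo transfer (4-acetamidobenzenesulfonyl azide, Et3N, MeCN) gives 3-(3,4-dimethoxyphenyl)propyl 2-diazo-3-oxobutanoate F7, and deacylative cleavage with LiOH in aqueous MeCN at rt gives 5.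

**Further compounds**

F1 | step 3 | 3-(3,4-dimethoxyphenyl)propanoic acid | COc1ccc(CCC(=O)O)cc1OC
F2 | step 3 | (S)-4-benzyl-3-[3-(3,4-dimethoxyphenyl)propanoyl]oxazolidin-2-one | COc1ccc(CCC(=O)N2[C@@H](Cc3ccccc3)COC2=O)cc1OC
F3 | step 3 | tert-butyl (3R)-4-[(4S)-4-benzyl-2-oxooxazolidin-3-yl]-3-(3,4-dimethoxybenzyl)-4-oxobutanoate | COc1ccc(C[C@H](CC(=O)OC(C)(C)C)C(=O)N2[C@@H](Cc3ccccc3)COC2=O)cc1OC
F4 | step 3 | tert-butyl (3R)-4-(3,4-dimethoxyphenyl)-3-(hydroxymethyl)butanoate | COc1ccc(C[C@H](CC(=O)OC(C)(C)C)CO)cc1OC
F5 | step 6 | diethyl [(4S)-4-(3,4-dimethoxybenzyl)-2-oxotetrahydrofuran-3-yl]phosphonate, C3 as both epimers | COc1ccc(C[C@H]2COC(=O)C2P(=O)(OCC)OCC)cc1OC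
F6 | step 2 | 3-(3,4-dimethoxyphenyl)propyl 3-oxobutanoate | COc1ccc(CCCOC(=O)CC(C)=O)cc1OC
F7 | step 2 | 3-(3,4-dimethoxyphenyl)propyl 2-diazo-3-oxobutanoate | COc1ccc(CCCOC(=O)C(=[N+]=[N-])C(C)=O)cc1OC
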